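## Structural features

The target is a cyclobutane in which every ring carbon is a stereocentre. C1 carries H and a methyl ester, C2 carries H and a free carboxylic acid, and C3 and C4 are quaternary, each bearing a methyl group and a 4-methoxy-3-methyl-2-oxopyran-6-yl ring attached through its C6. The two carboxyl groups are cis to each other and to both ring methyls; the two pyranones share the opposite face. Without the ester/acid difference the molecule would have a mirror plane through the midpoints of C1–C2 and C3–C4, so its chirality (1R,2S,3R,4S in this numbering) rests only on which of two enantiotopic carboxyls is esterified. Fragile points are the epimerisable C1–H and C2–H, the pyranones (vinylogous ester-lactones, opened by hydroxide or strong nucleophiles) and the crowded C3–C4 bond between two quaternary carbons. The real difficulty is the cis vicinal quaternary pair on a four-membered ring, together with telling the two carboxyls apart. The key step exploits C1 and C2: they are neighbouring methines with carboxyl groups on one face, so inserting a nitrogen between them turns the cyclobutane into a cis-pyrrolidine-2,5-dicarboxylate, the cycloadduct of a symmetric azomethine ylide with a Z-alkene that supplies C3 and C4.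

## Logic of the disconnections

16 is traced to 15 by turning the C2 acid back into a methyl ester. This restores the mirror plane, so 15 and everything before it is meso or achiral and no chiral reagent is carried through the sequence. The forward step must choose one of two enantiotopic esters, stop after one hydrolysis and leave both lactones alone, which calls for an esterase at neutral pH.

In 15 the two O–CH3 bonds at C4' of the pyranones are cut, giving 14. The 4-hydroxypyranone is what a malonyl annulation delivers directly. The forward step must alkylate the 4-oxygen rather than the ring carbonyl oxygen, with a base too weak to epimerise C1 or C2.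

In each pyranone of 14 the bonds C4'–C5' and O1'–C2' are cut. This removes C2', C3' (with its methyl) and C4' as one three-carbon bis-electrophile, 13, and leaves only a two-carbon enol unit on C3 and on C4, as in 11. Both heterocycles disappear in one move. The forward step must acylate each enol ether at carbon, then close at oxygen, on both arms and without base.

11 is 10 with both ketones enolised toward their only hydrogen-bearing side (two O–Si bonds cut), and 13 is the bis(acid chloride) of 12. Silylation must distinguish ketone from ester α-hydrogens and must not let one enol unit add to the neighbouring ketone.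

The C1–C2 bond of 10 is cut and a nitrogen atom is placed between the two carbons, giving 7. C1 and C2 are chosen because they are the only ring carbons that carry hydrogen and a radical-stabilising ester, and they are cis. The strained ring with its quaternary pair becomes a five-membered cycloadduct. The forward step must extrude nitrogen with retention at both carbons, couple faster than C3–C4 cleaves, and tolerate two free methyl ketones; these are carried unprotected to save steps, with a masked variant held in reserve.

In 7 the bonds C1–C4 and C2–C3 (target numbering) are cut, separating a symmetric C–N–C unit, 6, from a four-carbon Z-alkene, 3; 6 is cut at C=N into 4 and 5. Four stereocentres reduce to one alkene geometry, one ylide shape and one approach mode. The forward step must keep 3 in its Z form, react at both ends of a tetrasubstituted alkene and approach exo. For that reason 6 is made before 3 is admitted, so the primary amine never meets the enedione.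

3 is closed in thought through one oxygen to 2, whose ring guarantees the cis geometry, and 2 is the cyclodehydration product of 1. The oxidant must stop at the enedione and not isomerise it.

## Other disconnections considered

Alternative 1: The cut is the C3'–C4' bond of each pyranone. In the forward step the bis[(Z)-enol propionate] A2, with a –C(OCOEt)=CH–CO2Me arm on each of C3 and C4, would be treated with LiN(SiMe3)2. Each propionate enolate would attack the methyl ester held cis across the enol double bond (intramolecular Claisen condensation) to give bis(hydroxypyranone) A1, which has a methyl ester at C1 and a tert-butyl ester at C2.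
- In its favour: ring oxygen, C5'–C6' double bond and 3'-methyl are fixed before closure, and no acid chloride is needed.
- Better than the chosen plan on one point: the carboxyls of A1 are already different, so the end (O-methylation, then acidolysis of the tert-butyl ester) is not stereodetermining, whereas the chosen plan sets absolute configuration in its last step.
- Against it: the differentiation is only moved upstream. A2 needs an enantioenriched cyclobutane with two different esters, and each side chain must be taken to a β-keto ester and then to a geometrically pure Z enol ester.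
- Mechanistically, the electrophile is a deactivated β-acyloxy enoate, and at least four equivalents of strong base face two epimerisable hydrogens and enol esters prone to acyl transfer.
- On making the cyclobutane the two plans are equal, since this alternative does not address it. It would cost about three operations for the pyranone pair against two (steps 5 and 7).

Alternative 2: The cuts are the two exocyclic bonds from C1 and C2 to their carboxyl carbons. The bicyclic cyclobutene anhydride A4 would be bis-methoxycarbonylated under CO in methanol with catalytic PdCl2 (divalent palladium) and CuCl2 as oxidant. A methoxycarbonylpalladium species should add syn from the convex face, and the alkylpalladium, which has no syn β-hydrogen, should insert CO to give diester anhydride A3.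
- In its favour: syn addition gives the cis diester, convex-face attack places it anti to the anhydride as the target requires, and the two pairs of carboxyls emerge differentiated.
- Better than the chosen plan on one point: the ring would come from a photocycloaddition with no biradical of the type of 9, so ring formation is more certain.
- Against it: the convex face is flanked by the two angular methyls. More seriously, each anhydride carbonyl of A3 sits on a quaternary carbon and must become a pyranone C6, which means a twofold ketone synthesis on a cis-diacid that prefers to re-close, in the presence of two methyl esters.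
- A3 is meso, so the enantiotopic-group problem is equal in both plans.
- Step economy is worse: about two steps to A4, one to A3 and at least four more to a compound of the type of 10, against four steps to 10, with pressurised CO and stoichiometric CuCl2 besides.

Alternative 3: The cut goes through the ring, bonds C1–C4 and C2–C3. Sensitised irradiation of 2,3-dimethylmaleic anhydride A6 with maleic anhydride A7 would join the two cis-locked alkenes to the cis,anti,cis dianhydride A5.
- Better than the chosen plan on step economy to the carbocycle: one step from two bulk chemicals would build the ring and all four stereocentres in the right relative sense, against four steps to 10.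
- Also better on absolute configuration: the unhindered anhydride on C1/C2 could be opened by methanol under a cinchona alkaloid, where the sense can be chosen through the pseudoenantiomer, which an enzyme does not allow.
- Against it: both partners also dimerise, so the crossed adduct would compete with two homodimers.
- The anhydride on the quaternary carbons would again have to be elaborated into two pyranones; carbon nucleophiles tend to stop at lactones or keto acids, and the free acid from an early methanolysis would need protection.
- Mechanistically the photocycloaddition is at least as secure as the nitrogen extrusion, but the chosen plan brings the two methyl ketones in ready-made and so is shorter overall.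

Key step: step 4

Assumption: pig liver esterase is taken to cleave the ester on the S-configured carbon C2 of 15; this sense cannot be deduced for so substituted a substrate, and if the enzyme prefers the C1 ester the fallback for step 9 supplies the same enantiomer.

## Route

Step 1
Reactants: 1 3,4-dimethylhexane-2,5-dione (commercial mixture of diastereomers)
Product: 2 2,3,4,5-tetramethylfuran
Conditions: TsOH·H2O (5 mol %), toluene, reflux, Dean–Stark trap
Reagents that add atoms: none
Why: Paal–Knorr furan synthesis; acid-catalysed cyclodehydration of the 1,4-diketone is driven by water removal and aromatisation, and both diastereomers of 1 converge because the stereocentres are lost.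

Step 2
Reactants: 2 2,3,4,5-tetramethylfuran
Product: 3 (Z)-3,4-dimethylhex-3-ene-2,5-dione
Conditions: mCPBA (1.05 equiv), CH2Cl2, −20 to 0 °C, dark; cold aq. NaHCO3 wash
Reagents that add atoms: mCPBA (3-chloroperoxybenzoic acid), O=C(OO)c1cccc(Cl)c1
Why: Peracid oxidative ring opening of a furan (epoxidation of one ring double bond, then opening to the enedione); the Z geometry is inherited from the ring, and low temperature, exclusion of light and prompt removal of the acid should prevent Z to E isomerisation.

Step 3
Reactants: 3 (Z)-3,4-dimethylhex-3-ene-2,5-dione; 4 glycine methyl ester hydrochloride; 5 methyl glyoxylate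
Product: 7 dimethyl (2R,3R,4S,5S)-3,4-diacetyl-3,4-dimethylpyrrolidine-2,5-dicarboxylate (meso), via glyoxylate imine 6 (not isolated)
Conditions: 4 (1.2 equiv), 5 (1.25 equiv), Et3N (1.2 equiv), 4 Å MS, THF, rt; then 3, Cu(CH3CN)4PF6 (5 mol %), (R)-DTBM-SEGPHOS (5.5 mol %), Et3N (10 mol %), 0 °C to rt
Reagents that add atoms: none
Why: Imine condensation followed by a 1,3-dipolar cycloaddition of the N-metalated azomethine ylide catalysed by monovalent copper. The N,O-chelated ylide is W-shaped (2,5-cis esters) and adds suprafacially to the Z-alkene (cis acetyls), while the bulky bisphosphine should disfavour the endo approach, so the esters end up anti to the acetyls and cis to the ring methyls, as the target requires. The ligand's handedness is irrelevant because 7 is meso, and forming 6 first keeps the primary amine away from the enedione.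

Step 4
Reactants: 7 dimethyl (2R,3R,4S,5S)-3,4-diacetyl-3,4-dimethylpyrrolidine-2,5-dicarboxylate
Product: 10 dimethyl (1R,2S,3R,4S)-3,4-diacetyl-3,4-dimethylcyclobutane-1,2-dicarboxylate (meso), via 1,1-diazene 8 (not isolated), via 1,4-biradical 9 (not isolated)
Conditions: PhI(OH)OTs (2.5 equiv), NH2CO2NH4 (8 equiv), CF3CH2OH, 80 °C
Reagents that add atoms: none
Why: The trivalent iodine reagent and ammonia released from the carbamate form an electrophilic iodonitrene that transfers nitrogen to the secondary amine of 7; loss of iodobenzene leaves 1,1-diazene 8, which expels dinitrogen to give singlet 1,4-biradical 9 with its centres at C1 and C2, each conjugated with an ester. The closest known reaction type is the contraction of polysubstituted pyrrolidines, including 2-carboxylates from ylide cycloadditions, to cyclobutanes with this reagent pair. The four-membered ring closes by direct coupling of the two radical termini (bond C1–C2), a five-to-four ring contraction by extrusion rather than a polar cyclisation. C1 and C2 keep the configuration they had as C2 and C5 of the pyrrolidine because the singlet pair should couple before rotation about C1–C4 or C2–C3; C3 and C4 are untouched, so the product stays meso. The selectivity needed is coupling over scission of the crowded C3–C4 bond; the ester groups stabilise both radical centres, the singlet state allows near-barrierless coupling, and the vicinal quaternary carbons hold the termini close. The ketones are neopentylic, enolise only at CH3 and slowly in the ammonia-buffered medium, and the iodine reagent is consumed by ammonia first, so α-oxidation should not compete.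

Step 5
Reactants: 10 dimethyl (1R,2S,3R,4S)-3,4-diacetyl-3,4-dimethylcyclobutane-1,2-dicarboxylate
Product: 11 dimethyl (1R,2S,3R,4S)-3,4-dimethyl-3,4-bis[1-(trimethylsilyloxy)ethenyl]cyclobutane-1,2-dicarboxylate
Conditions: TMSOTf (2.4 equiv), Et3N (3.5 equiv), CH2Cl2, −78 to 0 °C
Reagents that add atoms: trimethylsilyl trifluoromethanesulfonate, C[Si](C)(C)OS(=O)(=O)C(F)(F)F
Why: Silyl enol ether formation by soft enolisation; each ketone can enolise only toward CH3, and the ester α-hydrogens at C1 and C2 are not acidic enough under these conditions, so no epimerisation is expected. Excess amine and low temperature should keep the silyl triflate from promoting a Mukaiyama aldol between one enol ether and the neighbouring ketone.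

Step 6
Reactants: 12 methylmalonic acid
Product: 13 methylmalonyl dichloride
Conditions: SOCl2 (3 equiv), DMF (cat.), 50 °C; distillation
Reagents that add atoms: thionyl chloride, O=S(Cl)Cl
Why: Standard acid chloride formation; the volatile by-products leave and the dichloride is purified by distillation.

Step 7
Reactants: 11 dimethyl (1R,2S,3R,4S)-3,4-dimethyl-3,4-bis[1-(trimethylsilyloxy)ethenyl]cyclobutane-1,2-dicarboxylate; 13 methylmalonyl dichloride
Product: 14 dimethyl (1R,2S,3R,4S)-3,4-bis(4-hydroxy-3-methyl-2-oxo-2H-pyran-6-yl)-3,4-dimethylcyclobutane-1,2-dicarboxylate (meso)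
Conditions: 13 (2.5 equiv), Et2O, −78 °C to rt
Reagents that add atoms: none
Why: Annulation of silyl enol ethers with a malonyl dichloride to 4-hydroxy-2-pyranones; C-acylation at the terminal enol carbon is followed by lactonisation of the enol oxygen onto the second acyl chloride. The medium is base-free, so C1 and C2 are not at risk, and the excess of 13 should favour one malonyl unit per arm.

Step 8
Reactants: 14 dimethyl (1R,2S,3R,4S)-3,4-bis(4-hydroxy-3-methyl-2-oxo-2H-pyran-6-yl)-3,4-dimethylcyclobutane-1,2-dicarboxylate
Product: 15 dimethyl (1R,2S,3R,4S)-3,4-bis(4-methoxy-3-methyl-2-oxo-2H-pyran-6-yl)-3,4-dimethylcyclobutane-1,2-dicarboxylate (meso)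
Conditions: Me2SO4 (2.5 equiv), K2CO3 (3 equiv), acetone, rt to 40 °C
Reagents that add atoms: dimethyl sulfate, COS(=O)(=O)OC
Why: O-alkylation of the ambident 4-hydroxypyranone anion; with the potassium salt and a hard methylating agent in acetone the 4-oxygen should be methylated, giving the 4-methoxy-2-pyranone rather than the 2-methoxy-4-pyranone. The carbonate is too weak a base to epimerise the ester α-carbons.

Step 9
Reactants: 15 dimethyl (1R,2S,3R,4S)-3,4-bis(4-methoxy-3-methyl-2-oxo-2H-pyran-6-yl)-3,4-dimethylcyclobutane-1,2-dicarboxylate
Product: 16 (1S,2R,3S,4R)-2-(methoxycarbonyl)-3,4-bis(4-methoxy-3-methyl-2-oxo-2H-pyran-6-yl)-3,4-dimethylcyclobutane-1-carboxylic acid (target)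
Conditions: pig liver esterase, 0.1 M phosphate buffer pH 7.5, DMSO (10 vol %), 30 °C; then acidify to pH 3
Reagents that add atoms: water, O
Why: Enzymatic desymmetrisation of a meso cis-1,2-diester by enantiotopic-group-selective hydrolysis; the chiral active site distinguishes the two esters and sets the absolute configuration, and the monoacid anion is a poor substrate, so hydrolysis should stop after one ester. Neutral pH should spare the pyranones and the α-stereocentres.

## Compound list

1 | 3,4-dimethylhexane-2,5-dione | CC(=O)C(C)C(C)C(C)=O | starting material
2 | 2,3,4,5-tetramethylfuran | Cc1oc(C)c(C)c1C | intermediate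
3 | (Z)-3,4-dimethylhex-3-ene-2,5-dione | CC(=O)/C(C)=C(/C)C(C)=O | intermediate
4 | glycine methyl ester hydrochloride | Cl.NCC(=O)OC | starting material
5 | methyl glyoxylate | COC(=O)C=O | starting material
6 | methyl (E)-N-(2-methoxy-2-oxoethylidene)glycinate | COC(=O)C/N=C/C(=O)OC | intermediate
7 | dimethyl (2R,3R,4S,5S)-3,4-diacetyl-3,4-dimethylpyrrolidine-2,5-dicarboxylate (meso) | COC(=O)[C@@H]1N[C@H](C(=O)OC)[C@@](C)(C(C)=O)[C@@]1(C)C(C)=O | intermediate
8 | 1,1-diazene (N-nitrene) of 7 | COC(=O)[C@@H]1[N+](=[N-])[C@H](C(=O)OC)[C@@](C)(C(C)=O)[C@@]1(C)C(C)=O | intermediate
9 | dimethyl meso-3,4-diacetyl-3,4-dimethylhexanedioate-2,5-diyl (singlet 1,4-biradical) | COC(=O)[CH][C@](C)(C(C)=O)[C@](C)(C(C)=O)[CH]C(=O)OC | intermediate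
10 | dimethyl (1R,2S,3R,4S)-3,4-diacetyl-3,4-dimethylcyclobutane-1,2-dicarboxylate (meso) | COC(=O)[C@@H]1[C@H](C(=O)OC)[C@@](C)(C(C)=O)[C@@]1(C)C(C)=O | intermediate
11 | dimethyl (1R,2S,3R,4S)-3,4-dimethyl-3,4-bis[1-(trimethylsilyloxy)ethenyl]cyclobutane-1,2-dicarboxylate | COC(=O)[C@@H]1[C@H](C(=O)OC)[C@@](C)(C(=C)O[Si](C)(C)C)[C@@]1(C)C(=C)O[Si](C)(C)C | intermediate
12 | methylmalonic acid | CC(C(=O)O)C(=O)O | starting material
13 | methylmalonyl dichloride | CC(C(=O)Cl)C(=O)Cl | intermediate
14 | dimethyl (1R,2S,3R,4S)-3,4-bis(4-hydroxy-3-methyl-2-oxo-2H-pyran-6-yl)-3,4-dimethylcyclobutane-1,2-dicarboxylate | COC(=O)[C@@H]1[C@H](C(=O)OC)[C@@](C)(c2cc(O)c(C)c(=O)o2)[C@@]1(C)c1cc(O)c(C)c(=O)o1 | intermediate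
15 | dimethyl (1R,2S,3R,4S)-3,4-bis(4-methoxy-3-methyl-2-oxo-2H-pyran-6-yl)-3,4-dimethylcyclobutane-1,2-dicarboxylate | COC(=O)[C@@H]1[C@H](C(=O)OC)[C@@](C)(c2cc(OC)c(C)c(=O)o2)[C@@]1(C)c1cc(OC)c(C)c(=O)o1 | intermediate
16 | (1S,2R,3S,4R)-2-(methoxycarbonyl)-3,4-bis(4-methoxy-3-methyl-2-oxo-2H-pyran-6-yl)-3,4-dimethylcyclobutane-1-carboxylic acid | COC(=O)[C@@H]1[C@H](C(=O)O)[C@@](C)(c2cc(OC)c(C)c(=O)o2)[C@@]1(C)c1cc(OC)c(C)c(=O)o1 | target

## Step count and least certain steps

Total step count: 9. Longest linear sequence: 8 steps (steps 1, 2, 3, 4, 5, 7, 8 and 9, from 1 to 16); step 6 is a one-step side branch.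

Step 4 (key step). The most likely failure is scission of the C3–C4 bond in biradical 9, which releases strain and forms two conjugated alkenes, running faster than radical coupling. A second is diversion of the iodine reagent and ammonia by the two free ketones (α-oxidation after enolisation, aminal formation). The fallback sets out from 7 and returns at 10. The cis-1,4-diketone is closed with HC(OMe)3 and MeOH under TsOH·H2O (1.2 equiv) to its cyclic bis(methyl ketal), dimethyl 1,3-dimethoxy-1,3,3a,6a-tetramethylhexahydro-1H-furo[3,4-c]pyrrole-4,6-dicarboxylate F1. F1 has no carbonyl to engage the reagents and no acyl group to stabilise fragmentation products. It is submitted to the same nitrogen deletion to give dimethyl 2,4-dimethoxy-1,2,4,5-tetramethyl-3-oxabicyclo[3.2.0]heptane-6,7-dicarboxylate F2, and aqueous acetic acid in THF then releases both ketones to give 10.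

Step 3. The most likely failure is slow addition to the twisted tetrasubstituted alkene. That leaves time for amine-promoted Z to E isomerisation or intramolecular aldol closure of 3 and for self-condensation of 6, and the exo over endo preference may also be insufficient. The fallback sets out from 3 and returns at 7. The dipole is generated without metal or base by thermal conrotatory ring opening of dimethyl trans-1-(4-methoxyphenyl)aziridine-2,3-dicarboxylate F3 (from dimethyl 2,3-dibromosuccinate and 4-methoxyaniline) in toluene at 110 °C in the presence of 3. The trans aziridine opens to the ylide that leads to cis-2,5 esters, and the neutral medium spares 3. The cycloadduct, dimethyl (2R,3R,4S,5S)-3,4-diacetyl-1-(4-methoxyphenyl)-3,4-dimethylpyrrolidine-2,5-dicarboxylate F4, is separated from any diastereomer and dearylated with (NH4)2Ce(NO3)6 in aqueous acetonitrile at 0 °C to give 7.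

Step 7. The most likely failure is incomplete twofold annulation: hydrogen chloride from the first ring closure can desilylate the second enol ether, or one malonyl unit can bridge both arms. The fallback sets out from 10 and returns at 14, bypassing 11. Soft enolisation of both ketones with MgBr2·OEt2 and i-Pr2NEt in CH2Cl2 and C-acylation with methyl 3-chloro-2-methyl-3-oxopropanoate should give the bis(3,5-dioxo ester), dimethyl (1R,2S,3R,4S)-3,4-bis(5-methoxy-4-methyl-3,5-dioxopentanoyl)-3,4-dimethylcyclobutane-1,2-dicarboxylate F5. Heating F5 with DBU in toluene closes each 4-hydroxypyranone by lactonisation of the enol oxygen onto the terminal ester, giving 14.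

Step 9. The most likely failure is hydrolysis of the wrong enantiotopic ester, or poor acceptance of the bulky, sparingly soluble substrate by the enzyme, giving low conversion or low enantiomeric purity. The fallback sets out from 15 and returns at 16. Both esters are cleaved with Me3SnOH in 1,2-dichloroethane at 80 °C to the meso diacid, (1R,2S,3R,4S)-3,4-bis(4-methoxy-3-methyl-2-oxo-2H-pyran-6-yl)-3,4-dimethylcyclobutane-1,2-dicarboxylic acid F6. Warm acetic anhydride closes it to the cyclic anhydride, (1R,5S,6R,7S)-6,7-bis(4-methoxy-3-methyl-2-oxo-2H-pyran-6-yl)-6,7-dimethyl-3-oxabicyclo[3.2.0]heptane-2,4-dione F7. F7 is opened with methanol in toluene at −55 °C in the presence of quinidine or quinine; the pseudoenantiomer that directs methanol to the C1 carbonyl is chosen, and this gives 16.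

## Further compounds

F1 | step 4 | dimethyl 1,3-dimethoxy-1,3,3a,6a-tetramethylhexahydro-1H-furo[3,4-c]pyrrole-4,6-dicarboxylate (cyclic bis(methyl ketal) of 7, ketal carbons as a mixture) | COC(=O)[C@@H]1N[C@H](C(=O)OC)[C@]2(C)[C@@]1(C)C(C)(OC)OC2(C)OC
F2 | step 4 | dimethyl 2,4-dimethoxy-1,2,4,5-tetramethyl-3-oxabicyclo[3.2.0]heptane-6,7-dicarboxylate (cyclic bis(methyl ketal) of 10, ketal carbons as a mixture) | COC(=O)[C@@H]1[C@H](C(=O)OC)[C@]2(C)[C@@]1(C)C(C)(OC)OC2(C)OC
F3 | step 3 | dimethyl trans-1-(4-methoxyphenyl)aziridine-2,3-dicarboxylate (racemic, one enantiomer drawn) | COC(=O)[C@H]1[C@H](C(=O)OC)N1c1ccc(OC)cc1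
F4 | step 3 | dimethyl (2R,3R,4S,5S)-3,4-diacetyl-1-(4-methoxyphenyl)-3,4-dimethylpyrrolidine-2,5-dicarboxylate (meso) | COC(=O)[C@@H]1N(c2ccc(OC)cc2)[C@H](C(=O)OC)[C@@](C)(C(C)=O)[C@@]1(C)C(C)=O
F5 | step 7 | dimethyl (1R,2S,3R,4S)-3,4-bis(5-methoxy-4-methyl-3,5-dioxopentanoyl)-3,4-dimethylcyclobutane-1,2-dicarboxylate (side-chain methine carbons as a mixture) | COC(=O)[C@@H]1[C@H](C(=O)OC)[C@@](C)(C(=O)CC(=O)C(C)C(=O)OC)[C@@]1(C)C(=O)CC(=O)C(C)C(=O)OC
F6 | step 9 | (1R,2S,3R,4S)-3,4-bis(4-methoxy-3-methyl-2-oxo-2H-pyran-6-yl)-3,4-dimethylcyclobutane-1,2-dicarboxylic acid (meso) | OC(=O)[C@@H]1[C@H](C(=O)O)[C@@](C)(c2cc(OC)c(C)c(=O)o2)[C@@]1(C)c1cc(OC)c(C)c(=O)o1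
F7 | step 9 | (1R,5S,6R,7S)-6,7-bis(4-methoxy-3-methyl-2-oxo-2H-pyran-6-yl)-6,7-dimethyl-3-oxabicyclo[3.2.0]heptane-2,4-dione (meso anhydride of F6) | O=C2[C@@H]1[C@H](C(=O)O2)[C@@](C)(c3cc(OC)c(C)c(=O)o3)[C@@]1(C)c1cc(OC)c(C)c(=O)o1
A1 | alternative 1 | 1-methyl 2-tert-butyl (1R,2S,3R,4S)-3,4-bis(4-hydroxy-3-methyl-2-oxo-2H-pyran-6-yl)-3,4-dimethylcyclobutane-1,2-dicarboxylate | COC(=O)[C@@H]1[C@H](C(=O)OC(C)(C)C)[C@@](C)(c2cc(O)c(C)c(=O)o2)[C@@]1(C)c1cc(O)c(C)c(=O)o1
A2 | alternative 1 | 1-methyl 2-tert-butyl (1R,2S,3R,4S)-3,4-bis[(Z)-3-methoxy-3-oxo-1-(propanoyloxy)prop-1-enyl]-3,4-dimethylcyclobutane-1,2-dicarboxylate | COC(=O)[C@@H]1[C@H](C(=O)OC(C)(C)C)[C@@](C)(/C(OC(=O)CC)=C/C(=O)OC)[C@@]1(C)/C(OC(=O)CC)=C/C(=O)OC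
A3 | alternative 2 | dimethyl meso-3,4-dimethylcyclobutane-1,2,3,4-tetracarboxylate 3,4-anhydride (esters anti to the anhydride) | COC(=O)[C@@H]1[C@H](C(=O)OC)[C@@](C)(C3=O)[C@@]1(C)C(=O)O3
A4 | alternative 2 | meso-1,2-dimethylcyclobut-3-ene-1,2-dicarboxylic anhydride (1,5-dimethyl-3-oxabicyclo[3.2.0]hept-6-ene-2,4-dione) | C1=C[C@@](C)(C2=O)[C@@]1(C)C(=O)O2
A5 | alternative 3 | meso cis,anti,cis-1,2-dimethylcyclobutane-1,2,3,4-tetracarboxylic dianhydride | O=C2[C@@H]1[C@H](C(=O)O2)[C@@](C)(C3=O)[C@@]1(C)C(=O)O3
A6 | alternative 3 | 2,3-dimethylmaleic anhydride | CC1=C(C)C(=O)OC1=O
A7 | alternative 3 | maleic anhydride | O=C1OC(=O)C=C1
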